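The constants were drawn at random within sensible limits, and the outcome is calculated.

Start from the amounts: the flask is charged with 26 mM of substrate, more than the 8.4 mM at which the solution saturates, so the gas has to pass in during the run.

    substrate → side product (k1 = 0.12 /h)
    gas phase ⇌ dissolved gas, rate k2*(csat - [dissolved gas]) (k2 = 1.0 /h, csat = 8.4 mM)
    substrate + dissolved gas → target (k3 = 62 /M/h)
    dissolved gas + target → over-reaction product (k4 = 2.3 /M/h)
substrate 26 mM; gas phase 8.4 mM (held); time 10 h
1. target at 10 h, in percent of the substrate charged
2. the change that raises the amount of target at 10 h, in percent of the substrate charged most ("none" if none brings more than 2 percentage points) (beta / alpha / none)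
3. amount of target at 10 h, in percent of the substrate charged, after beta
- at the start none of the gas is dissolved
- run time (flask): 10 h

Compare two half-lives. Dissolved gas lasts 0.43 h against substrate as charged, a pseudo-first-order loss, while transfer needs 0.693 h to halve a gap to saturation. Their ratio is the target step's rate constant times the charged substrate, over the transfer coefficient: the supply number N = 1.61.

Now set supply equal to use. [dissolved gas] is then saturation divided by one plus N times the fraction of substrate left, which is 3.22 mM with substrate as charged. By this reckoning target forms per side product at 1.66 with substrate as charged, rising to 4.34 as substrate goes. Integrating over the substrate gives me 71.0% as target, before any over-reaction and without the climb from no dissolved gas. Doubling the transfer coefficient (alpha) halves N to 0.805, but doubling the saturation concentration (beta) leaves N as it stands, so N gives no ranking of the two changes.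

The forecast says 60% (55% to 64%), lower than my figure, which stands before over-reaction; it picks alpha and gives 61% after beta, since doubling saturation “roughly doubles the over-reaction during the long tail”.

The flask gives 59.4%, best alpha with 4 percentage points against 0.82 points for beta, and 60.3% after beta. Half of its side product's turnover up to 10 h is done by 1.70 h, earlier than the 2.58 h for transfer, and at 1.00 h [dissolved gas] stood at 38.4% of saturation. At 5.00 h, with 14.8% of the substrate left, N gives 6.78 mM against 6.11 mM in the flask.

In the neighbour read at 2.50 h, 45.3% of the substrate is left, so N gives 4.86 mM. The neighbour holds 4.40 mM.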